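## Retrosynthetic overview

1. Target 16 ← (−)-olivil 15 by lipase acetylation of its only primary hydroxyl; 15 ← tri-O-benzyl ether 14 by hydrogenolysis.
2. The tetrahydrofuran ring of 14 ← acyclic triol 13 by benzylic C–O closure, which places the aryl group trans to CH2OBn.
3. 13 ← α-benzyl-α-hydroxy lactone 12 ← α-methylene lactone 8 by aryl conjugate addition and enolate hydroxylation, which sets the tertiary carbinol.
4. Key disconnection: 8 ← aldehyde 5 + allylic bromide 4. The β-carbon of an acrylate is used as a carbanion (β-metallated acrylate = homoenolate, d3 donor), so two natively electrophilic carbons (aldehyde carbon and enoate β-carbon) are joined in a catalytic asymmetric chromium allylation; 4 ← Morita–Baylis–Hillman adduct of 1 and 2.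
5. Ring order: γ-lactone (step 3) → opened (step 5) → tetrahydrofuran (step 6).

Locants used below (lignan numbering): C7 = aryl-bearing CH–O, C8 = CH bearing C9H2O, C8′ = carbinol carbon bearing the benzyl group (C7′), C9′ = ring CH2–O.

Assumption: the (R,R)-configured ligand L* steers the allylchromium reagent to the Re face of 5; if the sense proves opposite, the (S,S)-antipode is used with no other change.

L* = (R,R)-1,8-bis(4-isopropyl-4,5-dihydrooxazol-2-yl)-3,6-diphenyl-9H-carbazole (tridentate carbazole bis(oxazoline) ligand).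

## Route

Step 1
Reactants: 1 (benzyloxy)acetaldehyde; 2 methyl acrylate
Product: 3 methyl 4-(benzyloxy)-3-hydroxy-2-methylidenebutanoate (racemic)
Conditions: DABCO (1.0 equiv), 2 (3 equiv), 1,4-dioxane/H2O 1:1, rt, 24–48 h
Reagents that add atoms: none
Why: Morita–Baylis–Hillman reaction of an unhindered α-alkoxy aldehyde with an acrylate; the carbinol centre needs no control because it is erased in step 2.

Step 2
Reactants: 3 methyl 4-(benzyloxy)-3-hydroxy-2-methylidenebutanoate
Product: 4 methyl (2Z)-4-(benzyloxy)-2-(bromomethyl)but-2-enoate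
Conditions: NBS (1.2 equiv), Me2S (1.4 equiv), CH2Cl2, 0 °C → rt, 12 h
Reagents that add atoms: N-bromosuccinimide, O=C1CCC(=O)N1Br
Why: Corey–Kim-type activation of the allylic alcohol as an alkoxysulfonium ion and SN2′ attack by bromide give the conjugated, thermodynamically preferred Z bromide (CH2Br cis to CH2OBn, vinylic H cis to the ester).

Step 3
Reactants: 4 methyl (2Z)-4-(benzyloxy)-2-(bromomethyl)but-2-enoate; 5 4-(benzyloxy)-3-methoxybenzaldehyde
Product: 8 (4R,5R)-5-[4-(benzyloxy)-3-methoxyphenyl]-4-[(benzyloxy)methyl]-3-methylideneoxolan-2-one, via silyl ether 6 (not isolated), via hydroxy ester 7 (not isolated)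
Conditions: CrCl2 (10 mol %), L* (12 mol %), Mn powder (2 equiv), iPr2NEt (0.3 equiv), TMSCl (1.5 equiv), THF, 0 °C → rt, 16 h; then 1 M HCl, THF, rt, 30 min; then PPTS (10 mol %), CH2Cl2, 40 °C
Reagents that add atoms: chlorotrimethylsilane, C[Si](C)(C)Cl (its silyl group is held in 6 only)
Why: Catalytic asymmetric Nozaki–Hiyama–Kishi 2-(alkoxycarbonyl)allylation followed by lactonisation: divalent chromium reduces 4 to an allyl species of trivalent chromium, a β-metallated acrylate (homoenolate equivalent), whose acrylate β-carbon attacks the aldehyde carbon through a closed chair transition state in which the ester-locked Z geometry puts CH2OBn axial and the aryl group equatorial (syn adduct), L* selects the Re face (C7 R and therefore C8 R), and the syn hydroxy ester closes to the 4,5-cis lactone.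

Step 4
Reactants: 8 (4R,5R)-5-[4-(benzyloxy)-3-methoxyphenyl]-4-[(benzyloxy)methyl]-3-methylideneoxolan-2-one; 9 1-(benzyloxy)-4-bromo-2-methoxybenzene
Product: 12 (3S,4R,5R)-5-[4-(benzyloxy)-3-methoxyphenyl]-3-{[4-(benzyloxy)-3-methoxyphenyl]methyl}-4-[(benzyloxy)methyl]-3-hydroxyoxolan-2-one, via aryl Grignard reagent 10 (not isolated), via magnesium enolate 11 (not isolated)
Conditions: 9 (1.4 equiv), Mg, THF, rt; CuBr·SMe2 (15 mol %), THF, −78 °C, add 8, −78 → −40 °C, 1 h; then 2-(phenylsulfonyl)-3-phenyloxaziridine (2.0 equiv), −78 → −40 °C; sat. aq. NH4Cl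
Reagents that add atoms: magnesium, [Mg] (held in 10 and 11 only); 2-(phenylsulfonyl)-3-phenyloxaziridine, O=S(=O)(c1ccccc1)N1OC1c1ccccc1
Why: Copper-catalysed conjugate addition of the aryl Grignard reagent to the exocyclic enoate gives a tetrasubstituted magnesium enolate, and Davis oxidation delivers oxygen to the ring face opposite the cis-disposed aryl and CH2OBn groups, so the new carbinol centre (3S) has OH anti to CH2OBn and the benzyl group syn to it.

Step 5
Reactants: 12 (3S,4R,5R)-α-benzyl-α-hydroxy lactone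
Product: 13 (2S,3R,4R)-4-[4-(benzyloxy)-3-methoxyphenyl]-2-{[4-(benzyloxy)-3-methoxyphenyl]methyl}-3-[(benzyloxy)methyl]butane-1,2,4-triol
Conditions: LiAlH4 (3 equiv), THF, 0 °C → rt, 2 h; Rochelle-salt work-up
Reagents that add atoms: none
Why: Hydride reduction of the lactone to the 1,4-diol; no stereocentre is touched and the benzyl ethers are inert.

Step 6
Reactants: 13 (2S,3R,4R)-triol
Product: 14 (3S,4R,5S)-5-[4-(benzyloxy)-3-methoxyphenyl]-3-{[4-(benzyloxy)-3-methoxyphenyl]methyl}-4-[(benzyloxy)methyl]oxolan-3-ol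
Conditions: camphorsulfonic acid (20 mol %), CH2Cl2 (0.01 M), 0 °C → rt, 1–2 h, followed by TLC; Et3N quench
Reagents that add atoms: none
Why: Acid-promoted SN1 cyclodehydration: the para-alkoxybenzyl cation at C7 is captured 5-exo by the primary hydroxyl, and under these reversible conditions C7 is re-set to the isomer with the aryl group trans to CH2OBn (5S), the only one that keeps the aryl group off the face carrying both CH2OBn and the benzyl group.

Step 7
Reactants: 14 tri-O-benzyl-olivil
Product: 15 (−)-olivil, (3S,4R,5S)-5-(4-hydroxy-3-methoxyphenyl)-3-[(4-hydroxy-3-methoxyphenyl)methyl]-4-(hydroxymethyl)oxolan-3-ol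
Conditions: H2 (1 atm), 10 % Pd/C, EtOAc/EtOH 1:1, rt, stopped at full debenzylation
Reagents that add atoms: none
Why: Hydrogenolysis of the three O-benzyl ethers, which are cleaved much faster under neutral conditions than the hindered secondary benzylic ring C–O bond.

Step 8
Reactants: 15 (−)-olivil
Product: 16 olivil monoacetate, [(2S,3R,4S)-4-hydroxy-2-(4-hydroxy-3-methoxyphenyl)-4-[(4-hydroxy-3-methoxyphenyl)methyl]oxolan-3-yl]methyl acetate
Conditions: immobilised Candida antarctica lipase B (Novozym 435), vinyl acetate (5 equiv), THF, 40 °C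
Reagents that add atoms: vinyl acetate, CC(=O)OC=C
Why: Lipase-catalysed irreversible transesterification acylates the single primary aliphatic hydroxyl and leaves the two phenols and the tertiary alcohol untouched.

## Compound list

1 | (benzyloxy)acetaldehyde | O=CCOCc1ccccc1 | starting material
2 | methyl acrylate | C=CC(=O)OC | starting material
3 | methyl 4-(benzyloxy)-3-hydroxy-2-methylidenebutanoate (racemic) | C=C(C(=O)OC)C(O)COCc1ccccc1 | intermediate
4 | methyl (2Z)-4-(benzyloxy)-2-(bromomethyl)but-2-enoate | BrC/C(C(=O)OC)=C\COCc1ccccc1 | intermediate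
5 | 4-(benzyloxy)-3-methoxybenzaldehyde (O-benzylvanillin) | COc1cc(C=O)ccc1OCc1ccccc1 | starting material
6 | methyl (3R,4R)-4-[4-(benzyloxy)-3-methoxyphenyl]-3-[(benzyloxy)methyl]-2-methylidene-4-[(trimethylsilyl)oxy]butanoate (syn; formed in the flask) | COC(=O)C(=C)[C@H](COCc1ccccc1)[C@@H](O[Si](C)(C)C)c1ccc(OCc2ccccc2)c(OC)c1 | intermediate
7 | methyl (3R,4R)-4-[4-(benzyloxy)-3-methoxyphenyl]-3-[(benzyloxy)methyl]-4-hydroxy-2-methylidenebutanoate (syn; formed in the flask) | COC(=O)C(=C)[C@H](COCc1ccccc1)[C@@H](O)c1ccc(OCc2ccccc2)c(OC)c1 | intermediate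
8 | (4R,5R)-5-[4-(benzyloxy)-3-methoxyphenyl]-4-[(benzyloxy)methyl]-3-methylideneoxolan-2-one (4,5-cis) | C=C1C(=O)O[C@@H](c2ccc(OCc3ccccc3)c(OC)c2)[C@H]1COCc1ccccc1 | intermediate
9 | 1-(benzyloxy)-4-bromo-2-methoxybenzene | COc1cc(Br)ccc1OCc1ccccc1 | starting material
10 | [4-(benzyloxy)-3-methoxyphenyl]magnesium bromide (formed in the flask) | COc1cc([Mg]Br)ccc1OCc1ccccc1 | intermediate
11 | bromomagnesium (4R,5R)-5-[4-(benzyloxy)-3-methoxyphenyl]-3-{[4-(benzyloxy)-3-methoxyphenyl]methyl}-4-[(benzyloxy)methyl]-4,5-dihydrofuran-2-olate (formed in the flask) | Br[Mg]OC1=C(Cc2ccc(OCc3ccccc3)c(OC)c2)[C@H](COCc2ccccc2)[C@H](c2ccc(OCc3ccccc3)c(OC)c2)O1 | intermediate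
12 | (3S,4R,5R)-5-[4-(benzyloxy)-3-methoxyphenyl]-3-{[4-(benzyloxy)-3-methoxyphenyl]methyl}-4-[(benzyloxy)methyl]-3-hydroxyoxolan-2-one | O=C1O[C@@H](c2ccc(OCc3ccccc3)c(OC)c2)[C@@H](COCc2ccccc2)[C@@]1(O)Cc1ccc(OCc2ccccc2)c(OC)c1 | intermediate
13 | (2S,3R,4R)-4-[4-(benzyloxy)-3-methoxyphenyl]-2-{[4-(benzyloxy)-3-methoxyphenyl]methyl}-3-[(benzyloxy)methyl]butane-1,2,4-triol | O[C@@H](c1ccc(OCc2ccccc2)c(OC)c1)[C@@H](COCc1ccccc1)[C@](O)(CO)Cc1ccc(OCc2ccccc2)c(OC)c1 | intermediate
14 | (3S,4R,5S)-5-[4-(benzyloxy)-3-methoxyphenyl]-3-{[4-(benzyloxy)-3-methoxyphenyl]methyl}-4-[(benzyloxy)methyl]oxolan-3-ol (tri-O-benzyl-olivil) | COc1cc(C[C@@]2(O)CO[C@H](c3ccc(OCc4ccccc4)c(OC)c3)[C@H]2COCc2ccccc2)ccc1OCc1ccccc1 | intermediate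
15 | (−)-olivil, (3S,4R,5S)-5-(4-hydroxy-3-methoxyphenyl)-3-[(4-hydroxy-3-methoxyphenyl)methyl]-4-(hydroxymethyl)oxolan-3-ol | COc1cc(C[C@@]2(O)CO[C@H](c3ccc(O)c(OC)c3)[C@H]2CO)ccc1O | intermediate
16 | olivil monoacetate, [(2S,3R,4S)-4-hydroxy-2-(4-hydroxy-3-methoxyphenyl)-4-[(4-hydroxy-3-methoxyphenyl)methyl]oxolan-3-yl]methyl acetate | COc1cc(C[C@@]2(O)CO[C@H](c3ccc(O)c(OC)c3)[C@H]2COC(C)=O)ccc1O | target

## Step count and risks

Total step count: 8. Longest linear sequence: 8 steps (1/2 → 16); both aryl units enter as commercial materials.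

The three steps most likely to fail:

Step 3 is the riskiest. The asymmetric chromium allylation is established for the parent 2-(alkoxycarbonyl)allyl bromide; the γ-(benzyloxymethyl) donor, its syn preference and the ligand sense are extrapolations. The fallback changes the metal and the mode of stereocontrol and sets out from 3. Acetylation (Ac2O, DMAP, CH2Cl2) gives methyl 3-acetoxy-4-(benzyloxy)-2-methylidenebutanoate F1. Copper-catalysed SN2′ borylation (B2pin2, CuCl, LiCl, KOAc, DMF, rt) gives methyl (2E)-4-(benzyloxy)-2-[(4,4,5,5-tetramethyl-1,3,2-dioxaborolan-2-yl)methyl]but-2-enoate F2, in which boron is cis to CH2OBn (the geometry of 4; the descriptor changes only because boron ranks below oxygen). Allylboration of 5 catalysed by the chiral phosphoric acid (R)-TRIP (toluene, −30 °C → rt) goes through a closed chair transition state to syn 7, and PPTS closes it to the cis lactone. The fallback comes back to the route at 8.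

Step 4 may fail because the hindered magnesium enolate 11 can be oxidised slowly, and leftover Grignard reagent or copper can consume the oxaziridine. The fallback puts the oxygen in first and avoids the enolate; it sets out from 8. Dimethyldioxirane (acetone, rt) epoxidises the exocyclic alkene on the face opposite both ring substituents to give (3R,6R,7R)-6-[4-(benzyloxy)-3-methoxyphenyl]-7-[(benzyloxy)methyl]-1,5-dioxaspiro[2.4]heptan-4-one F3. Grignard reagent 10 with CuBr·SMe2 (THF, −40 °C) then opens the epoxide at its CH2 terminus. The fallback comes back to the route at 12.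

Step 6 may fail because the benzylic cation can also be trapped by the electron-rich benzyl ring (aryltetralin of the cyclo-olivil type), or the closure can stop short of full trans selectivity. The fallback avoids acid on the protected series and sets out from 13. Hydrogenolysis (H2, Pd/C, EtOAc/EtOH) first gives (2S,3R,4R)-4-(4-hydroxy-3-methoxyphenyl)-2-[(4-hydroxy-3-methoxyphenyl)methyl]-3-(hydroxymethyl)butane-1,2,4-triol F4. Its free para-hydroxybenzyl alcohol forms the neutral para-quinone methide under near-neutral conditions (PPTS, MeCN, rt, or pH 7 buffer/MeCN, 60 °C), and the primary hydroxyl closes onto it to give the trans ring. This bypasses 14 and step 7, and the fallback comes back to the route at 15.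

## Further compounds

F1 | step 3 | methyl 3-acetoxy-4-(benzyloxy)-2-methylidenebutanoate (racemic) | C=C(C(=O)OC)C(OC(C)=O)COCc1ccccc1
F2 | step 3 | methyl (2E)-4-(benzyloxy)-2-[(4,4,5,5-tetramethyl-1,3,2-dioxaborolan-2-yl)methyl]but-2-enoate | COC(=O)/C(CB1OC(C)(C)C(C)(C)O1)=C/COCc1ccccc1
F3 | step 4 | (3R,6R,7R)-6-[4-(benzyloxy)-3-methoxyphenyl]-7-[(benzyloxy)methyl]-1,5-dioxaspiro[2.4]heptan-4-one | O=C1O[C@@H](c2ccc(OCc3ccccc3)c(OC)c2)[C@@H](COCc2ccccc2)[C@]12OC2
F4 | step 6 | (2S,3R,4R)-4-(4-hydroxy-3-methoxyphenyl)-2-[(4-hydroxy-3-methoxyphenyl)methyl]-3-(hydroxymethyl)butane-1,2,4-triol | O[C@@H](c1ccc(O)c(OC)c1)[C@@H](CO)[C@](O)(CO)Cc1ccc(O)c(OC)c1
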